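1. From one target reading it is impossible to tell where the rest of the solid substrate stands: at its highest reading in the north-west run target is 7.5% of the charge, so 92.5% of the solid substrate is not target at that reading. It may be still solid, dissolved or turned into something else.

2. Partner looks ample by its charge, 2 equiv. Yet south, with 4 equiv, peaks at just 8.4%. So I suspect partner is lost elsewhere, and that it is the limiting reagent despite its larger charge.

| flask | solid substrate | partner | protic impurity | remark | time |
|---|---|---|---|---|---|
| north-west | 0.25 M | 2 equiv | 0.35 M | run made earlier |  |
| east | 0.25 M | 2 equiv | 0.55 M | run made earlier |  |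
| south | 0.25 M | 4 equiv | 0.25 M | run made earlier |  |
| flask | 0.25 M | 2.00 equiv | 0.250 M |  | 1.0 h |

| run | time / min | target / % | solid product / % |
|---|---|---|---|
| north-west | 10.0 | 4.9 | 0 |
| north-west | 25.0 | 7.5 | 0 |
| north-west | 50.0 | 5.9 | 0.5 |
| north-west | 80.0 | 4.1 | 0.4 |
| east | 6.00 | 3.4 | 0.3 |
| east | 12.0 | 5.9 | 0 |
| east | 30.0 | 7.3 | 0 |
| east | 80.0 | 4.7 | 0.5 |
| south | 6.00 | 4.7 | 0 |
| south | 12.0 | 7.8 | 0.1 |
| south | 30.0 | 8.4 | 0 |
| south | 80.0 | 5.1 | 0.2 |

(standard deviation of a reading: 0.3 percentage points)

- how much target and solid product together there is at 1.0 h, in percent of the solid substrate charged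
- concentration of dissolved substrate in solution at 1.0 h, in percent of saturation

- what is said of target includes solid product
- solid substrate, solid product is a solid; its amount is given per volume of the solution
- what was read earlier has a scatter of 0.3 percentage points, one standard deviation
- at the start none of the solid substrate is in solution
- dissolved substrate means what is dissolved; the solid is not counted in it

3. After the peak, target falls. From the last two readings of each run I take the logarithm of the ratio and divide by the time between them. North-west gives 0.0121 min⁻¹, east 0.00881 min⁻¹, south 0.00998 min⁻¹. Their mean is the loss constant of target, 0.0103 min⁻¹.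

4. With a scatter of 0.3 percentage points, I read these as one constant. South has twice the partner, yet its constant is lower than north-west's. A steady constant suggests a pseudo-first-order loss, with target meeting something whose concentration holds still. I take that to be dissolved substrate, fed by remaining solid. So I expect [dissolved substrate] close to saturation.

5. The flask differs from north-west in impurity, which I ignore. Carrying the 5.9% read at 50.0 min forward to 1.0 h gives 5.32%.

6. The forecast gives 5.2% and 10%, holding that “Dissolved substrate would then be largely consumed by 1 h”; on saturation I differ.

The flask gives 5.29% and 98.5% of saturation. Dissolved substrate already stood at 91.1% of saturation at 0.500 h. Carried from 1.0 h to 2.00 h, the loss constant turns 5.29% into 2.85%; the flask holds 2.74%.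

    solid product ⇌ target, rate k1*(cs1 - [target]) while solid is left; crystals form when [target] > cs1 (solubility = 0.0900 M, k = 9.20 min⁻¹)
    2 partner → homo dimer (k = 0.280 M⁻¹ min⁻¹)
    dissolved substrate + target → side product (k = 0.0690 M⁻¹ min⁻¹)
    partner → decomposed reagent (k = 0.120 min⁻¹)
    solid substrate ⇌ dissolved substrate, rate k5*(cs5 - [dissolved substrate]) while solid is left; crystals form when [dissolved substrate] > cs5 (solubility = 0.160 M, k = 0.0950 min⁻¹)
    solid substrate + protic impurity → quenched substrate (k = 0.0340 M⁻¹ min⁻¹)
    dissolved substrate + partner → target (k = 0.220 M⁻¹ min⁻¹)

For this flask left until 4.0 h, the loss constant gives 0.828%. The computed result is 0.733%.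

The data stem from a simulated flask with constants of no real substance, noise included.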